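**Retrosynthetic overview**

- The strategy rests on the only ring, the benzene ring, which carries oxygen on C1 and C3 and the C17 chain on C5: the alternating pattern of a fatty-acyl tetraketide folded by aldol condensation, so the ring is made last from an open chain.
- Key disconnection: the ring bond between the chain-bearing carbon C5 and its neighbour C4 (which keeps a CO2Me group until the end), leading back to a methyl 3,5,7-trioxotetracosadienoate in which C2 adds to C7; the extra carboxyl carbon is lost as CO2 afterwards.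
- The triketo ester is cut at C6–C7 into the trianion of methyl 3,5-dioxohexanoate (from methyl acetoacetate) and the Weinreb amide of a C18 (9Z,13S,15Z)-13-silyloxy dienoic acid.
- The C18 acid comes from dec-9-ynoic acid dianion (C10–C11 bond) and a bromide made from (S)-butane-1,2,4-triol via (S)-2-(2-bromoethyl)oxirane and but-1-ynyllithium (C14–C15 bond); one Lindlar reduction sets both Z-alkenes, and the stereocentre comes from the triol with its C–O bond never broken.
- Ring order: the benzene ring is the single ring and is formed in step 10; desilylation and saponification–decarboxylation follow.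

Key step: step 10

Assumption: HBr in acetic acid is taken to brominate both primary carbons of the triol by the acetoxonium pathway; the fallback to step 1 covers the case that it does not.

**Route**

Step 1
Reactants: 1 (S)-butane-1,2,4-triol
Product: 2 (2S)-1,4-dibromobutan-2-yl acetate
Conditions: HBr (33% in AcOH, excess), 0 °C → rt
Reagents that add atoms: hydrogen bromide, Br; acetic acid, CC(=O)O
Why: Acetoxonium-mediated bromoacetate formation from diols: the 1,2-diol reacts through a 2-methyl-1,3-dioxolan-2-ylium ion and the C4 hydroxyl through the six-membered acetoxonium ion of the C2 acetate, bromide opens both at the primary CH2, and the C2–O bond is never broken, so the (S) centre of the chiral pool is carried over unchanged.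

Step 2
Reactants: 2 (2S)-1,4-dibromobutan-2-yl acetate
Product: 3 (2S)-2-(2-bromoethyl)oxirane
Conditions: K2CO3, MeOH, 0 °C → rt
Reagents that add atoms: none
Why: Transesterification removes the acetate and the bromohydrin alkoxide closes the epoxide by 3-exo-tet Williamson displacement of the C1 bromide, much faster than 4-exo closure onto C4, with retention at the carbinol carbon.

Step 3
Reactants: 4 but-1-yne; 3 (2S)-2-(2-bromoethyl)oxirane
Product: 6 (3R)-1-bromooct-5-yn-3-ol, via but-1-ynyllithium 5 (not isolated)
Conditions: 4, n-BuLi, THF, −78 °C; BF3·OEt2, −78 °C; then 3, −78 °C; aq. NH4Cl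
Reagents that add atoms: none
Why: Yamaguchi–Hirao alkynylation: the lithium alkynyltrifluoroborate opens the BF3-activated epoxide at its terminal CH2 and does not displace the primary bromide at −78 °C, so the stereocentre is untouched (its descriptor becomes R only because the CIP ranking of the two CH2 arms changes).

Step 4
Reactants: 6 (3R)-1-bromooct-5-yn-3-ol
Product: 7 tert-butyl{[(3R)-1-bromooct-5-yn-3-yl]oxy}dimethylsilane
Conditions: TBSOTf, 2,6-lutidine, CH2Cl2, −78 → 0 °C
Reagents that add atoms: tert-butyldimethylsilyl trifluoromethanesulfonate, CC(C)(C)[Si](C)(C)OS(=O)(=O)C(F)(F)F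
Why: Silylation of the secondary alcohol with the silyl triflate and a hindered pyridine base is fast at low temperature and brings in no nucleophile that could attack the primary bromide.

Step 5
Reactants: 8 dec-9-ynoic acid; 7 tert-butyl{[(3R)-1-bromooct-5-yn-3-yl]oxy}dimethylsilane
Product: 10 (13S)-13-[(tert-butyldimethylsilyl)oxy]octadeca-9,15-diynoic acid, via dilithium dec-9-ynoate 9 (not isolated)
Conditions: 8, n-BuLi (2 equiv), THF/DMPU, −78 → 0 °C; then 7, 0 °C → rt; cold dilute HCl to pH 4
Reagents that add atoms: none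
Why: Acetylide alkylation of an ω-alkynoic acid dianion: the sp carbanion displaces the unhindered primary bromide by SN2 in the dipolar medium while the lithium carboxylate stays inert.

Step 6
Reactants: 10 (13S)-13-[(tert-butyldimethylsilyl)oxy]octadeca-9,15-diynoic acid
Product: 11 (9Z,13S,15Z)-13-[(tert-butyldimethylsilyl)oxy]octadeca-9,15-dienoic acid
Conditions: H2 (1 atm), Pd/CaCO3 poisoned with Pb(OAc)2 (Lindlar catalyst), quinoline, EtOAc, rt, stopped after 2 equiv H2
Reagents that add atoms: none
Why: Lindlar semihydrogenation adds H2 syn to both isolated internal alkynes and stops at the alkene on the lead-poisoned surface, so both Z double bonds should form in one operation.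

Step 7
Reactants: 11 (9Z,13S,15Z)-13-[(tert-butyldimethylsilyl)oxy]octadeca-9,15-dienoic acid
Product: 12 (9Z,13S,15Z)-13-[(tert-butyldimethylsilyl)oxy]-N-methoxy-N-methyloctadeca-9,15-dienamide
Conditions: CDI, CH2Cl2, rt; then MeNHOMe·HCl, rt
Reagents that add atoms: N,O-dimethylhydroxylamine hydrochloride, CNOC.Cl
Why: Activation as the acyl imidazolide and aminolysis gives the Weinreb amide, an acyl donor that forms a stable chelated tetrahedral adduct with carbanions and cannot over-react.

Step 8
Reactants: 13 methyl acetoacetate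
Product: 15 methyl 3,5-dioxohexanoate, via acetoacetate dianion 14 (not isolated)
Conditions: LiN(i-Pr)2 (2.1 equiv), THF, 0 °C; MeC(O)N(Me)OMe, −78 → 0 °C; dilute HCl
Reagents that add atoms: N-methoxy-N-methylacetamide, CC(=O)N(C)OC
Why: Dianion acylation of a β-keto ester: the terminal carbon of the dianion is its most nucleophilic site and is acetylated by the Weinreb amide through a chelate that collapses only on work-up.

Step 9
Reactants: 15 methyl 3,5-dioxohexanoate; 12 (9Z,13S,15Z)-13-[(tert-butyldimethylsilyl)oxy]-N-methoxy-N-methyloctadeca-9,15-dienamide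
Product: 17 methyl (15Z,19S,21Z)-19-[(tert-butyldimethylsilyl)oxy]-3,5,7-trioxotetracosa-15,21-dienoate, via dioxohexanoate trianion 16 (not isolated)
Conditions: 15 (1.5 equiv), LiN(i-Pr)2 (4.6 equiv), THF, −78 → 0 °C; then 12, −78 → −20 °C; AcOH, −78 °C
Reagents that add atoms: none
Why: Claisen-type acylation of a 1,3,5-tricarbonyl polyanion: the terminal CH2 of the trianion is the last-formed and most reactive carbanion and is acylated by the Weinreb amide, whose chelated adduct shields the new ketone until the acidic quench.

Step 10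
Reactants: 17 methyl (15Z,19S,21Z)-19-[(tert-butyldimethylsilyl)oxy]-3,5,7-trioxotetracosa-15,21-dienoate
Product: 19 methyl 2,4-dihydroxy-6-[(8Z,12S,14Z)-12-[(tert-butyldimethylsilyl)oxy]heptadeca-8,14-dien-1-yl]benzoate, via cyclic aldol adduct 18 (not isolated)
Conditions: K2CO3 (2 equiv), degassed MeOH, 0 °C → rt; then AcOH to pH 5, 40 °C
Reagents that add atoms: none
Why: Carbonate enolises C2, the methylene flanked by the ester and the C3 ketone, and this carbon adds to the C7 ketone (the former acyl carbon of the fatty acid) in an intramolecular aldol reaction; E1cB loss of water from adduct 18 and two enolisations then give the arene, which makes the sequence irreversible. The closest known reaction type is the base-mediated aldol cyclisation of 3,5,7-triketo esters to 2,4-dihydroxy-6-alkylbenzoates, the laboratory counterpart of alkylresorcinol-type polyketide cyclisation. The one ring, the benzene ring, closes in a 6-(enolendo)-exo-trig mode by forming the bond between the chain-bearing carbon and the carbon that carries CO2Me. No stereocentre is created: the two sp3 centres of 18 vanish on aromatisation and the remote (S)-silyloxy carbon is not involved. The step needs aldol closure (C2 onto C7) to win over Claisen closure (C6 onto the ester, giving an acylphloroglucinol), over O-acylation to a 4-hydroxy-2-pyrone and over attack by the singly activated C8 methylene; the ketone is a far better electrophile than the methyl ester, a potassium base in methanol offers no chelating divalent metal to activate the ester, and C8 is many pK units less acidic than C2. The Z-alkenes and the silyl ether lie far from every acidic site and are inert to carbonate and acetic acid.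

Step 11
Reactants: 19 methyl 2,4-dihydroxy-6-[(8Z,12S,14Z)-12-[(tert-butyldimethylsilyl)oxy]heptadeca-8,14-dien-1-yl]benzoate
Product: 20 methyl 2,4-dihydroxy-6-[(8Z,12S,14Z)-12-hydroxyheptadeca-8,14-dien-1-yl]benzoate
Conditions: HF·pyridine, pyridine/THF, 0 °C → rt
Reagents that add atoms: none
Why: Fluoride-mediated desilylation cleaves the secondary silyl ether through the strong Si–F bond under buffered conditions that leave the phenols, the ester and the Z-alkenes alone.

Step 12
Reactants: 20 methyl 2,4-dihydroxy-6-[(8Z,12S,14Z)-12-hydroxyheptadeca-8,14-dien-1-yl]benzoate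
Product: 22 5-[(8Z,12S,14Z)-12-hydroxyheptadeca-8,14-dien-1-yl]benzene-1,3-diol, via resorcylic acid 21 (not isolated)
Conditions: KOH, EtOH/H2O, reflux, Ar; then dilute HCl to pH 2, 50 °C
Reagents that add atoms: none
Why: Saponification and decarboxylation of a β-resorcylate: hot alkali hydrolyses the hindered ester and the acid loses CO2 readily by ipso-protonation ortho and para to the hydroxyls, while the isolated Z-alkenes and the homoallylic alcohol are not affected.

**Compound list**

1 | (S)-butane-1,2,4-triol | OC[C@@H](O)CCO | starting material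
2 | (2S)-1,4-dibromobutan-2-yl acetate | BrC[C@@H](OC(C)=O)CCBr | intermediate
3 | (2S)-2-(2-bromoethyl)oxirane | BrCC[C@H]1CO1 | intermediate
4 | but-1-yne | CCC#C | starting material
5 | but-1-yn-1-yllithium | [Li]C#CCC | intermediate
6 | (3R)-1-bromooct-5-yn-3-ol | CCC#CC[C@@H](O)CCBr | intermediate
7 | tert-butyl{[(3R)-1-bromooct-5-yn-3-yl]oxy}dimethylsilane | CCC#CC[C@@H](O[Si](C)(C)C(C)(C)C)CCBr | intermediate
8 | dec-9-ynoic acid | OC(=O)CCCCCCCC#C | starting material
9 | dilithium dec-9-ynoate (carboxylate and terminal acetylide) | [Li+].[Li+].[O-]C(=O)CCCCCCCC#[C-] | intermediate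
10 | (13S)-13-[(tert-butyldimethylsilyl)oxy]octadeca-9,15-diynoic acid | CCC#CC[C@@H](O[Si](C)(C)C(C)(C)C)CCC#CCCCCCCCC(=O)O | intermediate
11 | (9Z,13S,15Z)-13-[(tert-butyldimethylsilyl)oxy]octadeca-9,15-dienoic acid | CC/C=C\C[C@@H](O[Si](C)(C)C(C)(C)C)CC/C=C\CCCCCCCC(=O)O | intermediate
12 | (9Z,13S,15Z)-13-[(tert-butyldimethylsilyl)oxy]-N-methoxy-N-methyloctadeca-9,15-dienamide | CC/C=C\C[C@@H](O[Si](C)(C)C(C)(C)C)CC/C=C\CCCCCCCC(=O)N(C)OC | intermediate
13 | methyl acetoacetate | COC(=O)CC(C)=O | starting material
14 | dilithium dianion of methyl acetoacetate | [Li+].[Li+].C=C([O-])C=C([O-])OC | intermediate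
15 | methyl 3,5-dioxohexanoate | COC(=O)CC(=O)CC(C)=O | intermediate
16 | trilithium trianion of methyl 3,5-dioxohexanoate | [Li+].[Li+].[Li+].C=C([O-])C=C([O-])C=C([O-])OC | intermediate
17 | methyl (15Z,19S,21Z)-19-[(tert-butyldimethylsilyl)oxy]-3,5,7-trioxotetracosa-15,21-dienoate | CC/C=C\C[C@@H](O[Si](C)(C)C(C)(C)C)CC/C=C\CCCCCCCC(=O)CC(=O)CC(=O)CC(=O)OC | intermediate
18 | methyl 2-hydroxy-4,6-dioxo-2-[(8Z,12S,14Z)-12-[(tert-butyldimethylsilyl)oxy]heptadeca-8,14-dien-1-yl]cyclohexane-1-carboxylate (cyclic aldol adduct, ring stereocentres unassigned) | CC/C=C\C[C@@H](O[Si](C)(C)C(C)(C)C)CC/C=C\CCCCCCCC1(O)CC(=O)CC(=O)C1C(=O)OC | intermediate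
19 | methyl 2,4-dihydroxy-6-[(8Z,12S,14Z)-12-[(tert-butyldimethylsilyl)oxy]heptadeca-8,14-dien-1-yl]benzoate | CC/C=C\C[C@@H](O[Si](C)(C)C(C)(C)C)CC/C=C\CCCCCCCc1cc(O)cc(O)c1C(=O)OC | intermediate
20 | methyl 2,4-dihydroxy-6-[(8Z,12S,14Z)-12-hydroxyheptadeca-8,14-dien-1-yl]benzoate | CC/C=C\C[C@@H](O)CC/C=C\CCCCCCCc1cc(O)cc(O)c1C(=O)OC | intermediate
21 | 2,4-dihydroxy-6-[(8Z,12S,14Z)-12-hydroxyheptadeca-8,14-dien-1-yl]benzoic acid | CC/C=C\C[C@@H](O)CC/C=C\CCCCCCCc1cc(O)cc(O)c1C(=O)O | intermediate
22 | 5-[(8Z,12S,14Z)-12-hydroxyheptadeca-8,14-dien-1-yl]benzene-1,3-diol | CC/C=C\C[C@@H](O)CC/C=C\CCCCCCCc1cc(O)cc(O)c1 | target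

**Step count**

Total: 12 steps. Longest linear sequence: 11 steps (steps 1–7 and 9–12, from 1); step 8 is a one-step side branch.

**Steps most likely to fail**

Step 10 (key step). The closure may take the wrong course: Claisen attack of C6 on the ester, O-cyclisation to a pyrone, methoxide-induced retro-Claisen cleavage of the polyketone, or stalling at the aldol stage before dehydration. The fallback sets out from Weinreb amide 12 and comes back at resorcylate 19. Commercial 2,2,6-trimethyl-4H-1,3-dioxin-4-one is deprotonated with LiN(SiMe3)2 in THF at −78 °C and acetylated with acetyl chloride to give 2,2-dimethyl-6-(2-oxopropyl)-4H-1,3-dioxin-4-one F1. Its dianion (LiN(i-Pr)2, 2 equiv, THF, −78 °C) is acylated at the terminal carbon by 12 to give the diketo-dioxinone 6-[(12Z,16S,18Z)-16-[(tert-butyldimethylsilyl)oxy]-2,4-dioxohenicosa-12,18-dien-1-yl]-2,2-dimethyl-4H-1,3-dioxin-4-one F2. Et3N in CH2Cl2 at rt should then effect the same aldol closure and dehydration, now with the carboxyl locked inside the dioxinone so that neither Claisen nor pyrone closure is open, to give 5-[(8Z,12S,14Z)-12-[(tert-butyldimethylsilyl)oxy]heptadeca-8,14-dien-1-yl]-7-hydroxy-2,2-dimethyl-4H-1,3-benzodioxin-4-one F3. K2CO3 in MeOH opens the benzodioxinone by transesterification to 19.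

Step 9. The ester trianion may self-condense while it is generated, may abstract a proton from the amide α-methylene instead of adding, or may react through an internal site. The fallback sets out from 12 and comes back at triketo ester 17, using the better behaved dianion of a β-diketone. Dilithio pentane-2,4-dione (LiN(i-Pr)2, 2 equiv, THF, 0 °C) is acylated by 12 at its terminal carbon to give (14Z,18S,20Z)-18-[(tert-butyldimethylsilyl)oxy]tricosa-14,20-diene-2,4,6-trione F4. Three equivalents of LiN(i-Pr)2 ionise its methyl terminus, and carboxylation of the trianion with CO2 at −78 °C gives (15Z,19S,21Z)-19-[(tert-butyldimethylsilyl)oxy]-3,5,7-trioxotetracosa-15,21-dienoic acid F5. Immediate esterification with Me3SiCHN2 in toluene/MeOH at −20 °C, where the carboxylic acid reacts much faster than the enols, gives 17.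

Step 1. The isolated C4 hydroxyl may be acetylated instead of brominated, or the triol may cyclodehydrate to a tetrahydrofuran under the acid. The fallback sets out from 1 and comes back at epoxide 3 by protecting-group chemistry. Acetone with p-TsOH gives the five-membered acetonide 2-[(4S)-2,2-dimethyl-1,3-dioxolan-4-yl]ethan-1-ol F6. Appel bromination (CBr4, PPh3, CH2Cl2, 0 °C) gives (4S)-4-(2-bromoethyl)-2,2-dimethyl-1,3-dioxolane F7. Aqueous AcOH frees (2S)-4-bromobutane-1,2-diol F8. Selective sulfonylation of the primary hydroxyl (TsCl, Et3N, Bu2SnO cat., CH2Cl2, 0 °C) gives (2S)-4-bromo-2-hydroxybutyl 4-methylbenzenesulfonate F9. K2CO3 in MeOH closes the epoxide by 3-exo-tet displacement of the sulfonate to give 3.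

**Further compounds**

F1 | step 10 | 2,2-dimethyl-6-(2-oxopropyl)-4H-1,3-dioxin-4-one | CC(=O)CC1=CC(=O)OC(C)(C)O1
F2 | step 10 | 6-[(12Z,16S,18Z)-16-[(tert-butyldimethylsilyl)oxy]-2,4-dioxohenicosa-12,18-dien-1-yl]-2,2-dimethyl-4H-1,3-dioxin-4-one | CC/C=C\C[C@@H](O[Si](C)(C)C(C)(C)C)CC/C=C\CCCCCCCC(=O)CC(=O)CC1=CC(=O)OC(C)(C)O1
F3 | step 10 | 5-[(8Z,12S,14Z)-12-[(tert-butyldimethylsilyl)oxy]heptadeca-8,14-dien-1-yl]-7-hydroxy-2,2-dimethyl-4H-1,3-benzodioxin-4-one | CC/C=C\C[C@@H](O[Si](C)(C)C(C)(C)C)CC/C=C\CCCCCCCc1cc(O)cc2OC(C)(C)OC(=O)c12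
F4 | step 9 | (14Z,18S,20Z)-18-[(tert-butyldimethylsilyl)oxy]tricosa-14,20-diene-2,4,6-trione | CC/C=C\C[C@@H](O[Si](C)(C)C(C)(C)C)CC/C=C\CCCCCCCC(=O)CC(=O)CC(C)=O
F5 | step 9 | (15Z,19S,21Z)-19-[(tert-butyldimethylsilyl)oxy]-3,5,7-trioxotetracosa-15,21-dienoic acid | CC/C=C\C[C@@H](O[Si](C)(C)C(C)(C)C)CC/C=C\CCCCCCCC(=O)CC(=O)CC(=O)CC(=O)O
F6 | step 1 | 2-[(4S)-2,2-dimethyl-1,3-dioxolan-4-yl]ethan-1-ol | CC1(C)OC[C@H](CCO)O1
F7 | step 1 | (4S)-4-(2-bromoethyl)-2,2-dimethyl-1,3-dioxolane | CC1(C)OC[C@H](CCBr)O1
F8 | step 1 | (2S)-4-bromobutane-1,2-diol | OC[C@@H](O)CCBr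
F9 | step 1 | (2S)-4-bromo-2-hydroxybutyl 4-methylbenzenesulfonate | Cc1ccc(cc1)S(=O)(=O)OC[C@@H](O)CCBr
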